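**Strategy.** In indenone numbering, the cyclohexenone ring (C3a–C4(=O)–C5=C6–C7–C7a) is read as the aldol condensation product of a 1,5-diketone with carbonyls at C4 and C6. The plan exploits this 1,5-relationship through C3a, C7a and C7: the diketone is the strain-release retro-aldol product of a cyclobutanol in which C4 is still bonded to C7. In one operation the key step oxidises a bicyclo[3.2.0]heptane triol, cleaves the C4–C7 bond and closes the six-membered ring by forming the C5=C6 double bond. The cis angular methyls come unchanged from a [2+2] adduct. The precursor is assembled from a chroman acetaldehyde, a cyclobutanone and 2-methylbut-3-yn-2-ol.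

Key step: step 9

Assumption: the sense of induction of the BOXAX ligand (step 3) and of the pyrrolidine auxiliary (step 6) is assigned by analogy with related substrates; if either proves opposite, the antipodal ligand or auxiliary is used and nothing else changes. All numbered starting materials are taken as purchasable.

Step 1
Reactants: 1 4-methoxy-2-methylphenol
Product: 2 2-bromo-4-methoxy-6-methylphenol
Conditions: NBS, i-Pr2NH (cat.), CH2Cl2, 0 °C
Reagents that add atoms: N-bromosuccinimide (O=C1CCC(=O)N1Br)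
Why: Amine-catalysed NBS bromination of a phenol (electrophilic aromatic substitution) is ortho-selective and the para position is blocked by OMe, so bromine should enter the free ortho position.

Step 2
Reactants: 2 2-bromo-4-methoxy-6-methylphenol; 3 4-bromo-2-methylbut-1-ene
Product: 5 4-methoxy-2-methyl-6-(3-methylbut-3-en-1-yl)phenol, via (3-methylbut-3-en-1-yl)zinc bromide 4 (not isolated)
Conditions: 3, Zn, LiCl, THF, 40 °C; then 2, Pd(OAc)2 (cat.), SPhos (cat.), THF, 25–50 °C
Reagents that add atoms: none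
Why: Negishi sp3–sp2 cross-coupling with Pd/SPhos tolerates a free phenol, and the primary homoallylic zinc reagent should transmetallate and reductively eliminate faster than β-hydride elimination.

Step 3
Reactants: 5 4-methoxy-2-methyl-6-(3-methylbut-3-en-1-yl)phenol
Product: 6 methyl 2-[(2R)-6-methoxy-2,8-dimethylchroman-2-yl]acetate
Conditions: Pd(TFA)2 (cat.), (R,R)-Bn-BOXAX (cat.), p-benzoquinone, CO (1 atm), MeOH, rt
Reagents that add atoms: carbon monoxide ([C-]#[O+]); methanol (CO)
Why: Enantioselective domino Wacker/carbonylation: ligand-controlled 6-exo oxypalladation of the 1,1-disubstituted alkene by the phenol sets the quaternary C2, and the neopentyl alkylpalladium, having no β-hydrogen, is intercepted by CO insertion and methanolysis.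

Step 4
Reactants: 6 methyl 2-[(2R)-6-methoxy-2,8-dimethylchroman-2-yl]acetate
Product: 7 2-[(2R)-6-methoxy-2,8-dimethylchroman-2-yl]acetaldehyde
Conditions: DIBAL-H, CH2Cl2, −78 °C; Rochelle salt work-up
Reagents that add atoms: none
Why: Partial ester reduction: at −78 °C DIBAL-H stops at the tetrahedral aluminium hemiacetal, which gives the aldehyde on work-up without touching C2.

Step 5
Reactants: 8 (2R,5R)-2,5-dimethylpyrrolidine
Product: 9 1-[(2R,5R)-2,5-dimethylpyrrolidin-1-yl]ethan-1-one
Conditions: Ac2O, Et3N, CH2Cl2, 0 °C to rt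
Reagents that add atoms: acetic anhydride (CC(=O)OC(C)=O)
Why: Simple N-acylation of a secondary amine; the auxiliary stereocentres are untouched.

Step 6
Reactants: 9 1-[(2R,5R)-2,5-dimethylpyrrolidin-1-yl]ethan-1-one; 10 1,2-dimethylcyclopent-1-ene
Product: 13 (1S,5S)-1,5-dimethylbicyclo[3.2.0]heptan-6-one, via keteniminium triflate 11 (not isolated), via cyclobutaniminium triflate 12 (not isolated)
Conditions: Tf2O, 2,4,6-collidine, 10 (excess), ClCH2CH2Cl, 0 °C to reflux; then aq. NaHCO3, rt
Reagents that add atoms: water (O)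
Why: Keteniminium–alkene [2+2] cycloaddition: the keteniminium ion adds suprafacially across the ring alkene, which forces the two angular methyls cis, while the C2-symmetric pyrrolidine should select one of the two enantiomeric orientations of the symmetric alkene; hydrolysis frees the ketone and the auxiliary.

Step 7
Reactants: 13 (1S,5S)-1,5-dimethylbicyclo[3.2.0]heptan-6-one; 7 2-[(2R)-6-methoxy-2,8-dimethylchroman-2-yl]acetaldehyde; 14 2-methylbut-3-yn-2-ol
Product: 17 (1S,5S)-7-{1-hydroxy-2-[(2R)-6-methoxy-2,8-dimethylchroman-2-yl]ethyl}-6-(3-hydroxy-3-methylbut-1-yn-1-yl)-1,5-dimethylbicyclo[3.2.0]heptan-6-ol, via lithium aldolate 15 (not isolated), via dilithiated 2-methylbut-3-yn-2-ol 16 (not isolated)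
Conditions: 13, LDA, THF, −78 °C; 7, −78 °C; then 16 (from 14 and n-BuLi, THF, −78 to 0 °C, excess), −78 to −30 °C; aq. NH4Cl
Reagents that add atoms: none
Why: The kinetic lithium enolate (only C7 is enolisable) should undergo aldol addition to the aldehyde faster than proton transfer, and the lithium acetylide then adds 1,2 to the strained cyclobutanone carbonyl of the aldolate; the three new stereocentres need no control because all are destroyed in step 9.

Step 8
Reactants: 17 (1S,5S)-7-{1-hydroxy-2-[(2R)-6-methoxy-2,8-dimethylchroman-2-yl]ethyl}-6-(3-hydroxy-3-methylbut-1-yn-1-yl)-1,5-dimethylbicyclo[3.2.0]heptan-6-ol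
Product: 18 (1S,5S)-7-{1-hydroxy-2-[(2R)-6-methoxy-2,8-dimethylchroman-2-yl]ethyl}-6-(3-hydroxy-3-methylbutyl)-1,5-dimethylbicyclo[3.2.0]heptan-6-ol
Conditions: H2 (1 atm), Pd/C, EtOAc (trace Et3N), rt
Reagents that add atoms: none
Why: Heterogeneous hydrogenation saturates the alkyne, while the arene, the aryl ether and the tertiary alcohols should be inert under neutral conditions.

Step 9
Reactants: 18 (1S,5S)-7-{1-hydroxy-2-[(2R)-6-methoxy-2,8-dimethylchroman-2-yl]ethyl}-6-(3-hydroxy-3-methylbutyl)-1,5-dimethylbicyclo[3.2.0]heptan-6-ol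
Product: 21 (3aS,7aS)-5-(2-hydroxy-2-methylpropyl)-6-{[(2R)-6-methoxy-2,8-dimethylchroman-2-yl]methyl}-3a,7a-dimethyl-1,2,3,3a,7,7a-hexahydro-4H-inden-4-one, via 2-acylcyclobutanol 19 (not isolated), via 1,5-diketone 20 (not isolated)
Conditions: Dess–Martin periodinane, NaHCO3, CH2Cl2, 0 °C to rt; then KOH, MeOH, rt
Reagents that add atoms: none
Why: Dess–Martin oxidation of the only secondary alcohol gives β-hydroxy ketone 19, whose carbinol carbon is a cyclobutane carbon, so alkoxide formation triggers a strain-releasing retro-aldol (de Mayo-type) cleavage of the C6–C7 bond of the bicyclo[3.2.0]heptane to give 1,5-diketone 20. Base then enolises the tert-alkyl ketone at its only α-CH2, and this enolate adds to the side-chain ketone in a 6-(enolendo)-exo-trig aldol closure followed by E1cB loss of water to the tetrasubstituted enone; the closest known chemistry is the de Mayo fragmentation followed by the ring-closing aldol condensation of a Robinson annulation. No stereocentre is created: the three centres of uncertain configuration in 18 are all destroyed, and C3a, C7a and the chroman C2 are not touched. The selectivity needed is regiochemical; it should be secured because the enolate at the ring CH2 of the other ketone can only re-form the strained cyclobutanol, and the enolate next to the chroman would have to attack a neopentyl ketone to give an aldol that cannot dehydrate without severe strain, so only the desired closure is drained by dehydration. Mild base at room temperature is chosen so that ring closure outruns β-elimination of the aryloxide from the β-aryloxy ketone.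

**Compound list**

1 | 4-methoxy-2-methylphenol | COc1ccc(O)c(C)c1 | starting material
2 | 2-bromo-4-methoxy-6-methylphenol | COc1cc(C)c(O)c(Br)c1 | intermediate
3 | 4-bromo-2-methylbut-1-ene | C=C(C)CCBr | starting material
4 | (3-methylbut-3-en-1-yl)zinc bromide | C=C(C)CC[Zn]Br | intermediate (not isolated)
5 | 4-methoxy-2-methyl-6-(3-methylbut-3-en-1-yl)phenol | COc1cc(C)c(O)c(CCC(C)=C)c1 | intermediate
6 | methyl 2-[(2R)-6-methoxy-2,8-dimethylchroman-2-yl]acetate | COc1cc(C)c2c(c1)CC[C@](C)(CC(=O)OC)O2 | intermediate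
7 | 2-[(2R)-6-methoxy-2,8-dimethylchroman-2-yl]acetaldehyde | COc1cc(C)c2c(c1)CC[C@](C)(CC=O)O2 | intermediate
8 | (2R,5R)-2,5-dimethylpyrrolidine | C[C@@H]1CC[C@@H](C)N1 | starting material
9 | 1-[(2R,5R)-2,5-dimethylpyrrolidin-1-yl]ethan-1-one | C[C@@H]1CC[C@@H](C)N1C(C)=O | intermediate
10 | 1,2-dimethylcyclopent-1-ene | CC1=C(C)CCC1 | starting material
11 | (2R,5R)-1-ethenylidene-2,5-dimethylpyrrolidin-1-ium triflate (keteniminium salt) | C[C@@H]1CC[C@@H](C)[N+]1=C=C.[O-]S(=O)(=O)C(F)(F)F | intermediate (not isolated)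
12 | (2R,5R)-1-[(1S,5S)-1,5-dimethylbicyclo[3.2.0]heptan-6-ylidene]-2,5-dimethylpyrrolidin-1-ium triflate | C[C@@H]1CC[C@@H](C)[N+]1=C1[C@@]2(C)CCC[C@@]2(C)C1.[O-]S(=O)(=O)C(F)(F)F | intermediate (not isolated)
13 | (1S,5S)-1,5-dimethylbicyclo[3.2.0]heptan-6-one (cis-fused, angular methyls cis) | O=C1[C@@]2(C)CCC[C@@]2(C)C1 | intermediate
14 | 2-methylbut-3-yn-2-ol | CC(C)(O)C#C | starting material
15 | lithium alkoxide of (1S,5S)-7-{1-hydroxy-2-[(2R)-6-methoxy-2,8-dimethylchroman-2-yl]ethyl}-1,5-dimethylbicyclo[3.2.0]heptan-6-one (C7 and carbinol carbon uncontrolled) | COc1cc(C)c2c(c1)CC[C@](C)(CC(O[Li])C1C(=O)[C@@]3(C)CCC[C@]31C)O2 | intermediate (not isolated)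
16 | C,O-dilithiated 2-methylbut-3-yn-2-ol | [Li]C#CC(C)(C)O[Li] | intermediate (not isolated)
17 | (1S,5S)-7-{1-hydroxy-2-[(2R)-6-methoxy-2,8-dimethylchroman-2-yl]ethyl}-6-(3-hydroxy-3-methylbut-1-yn-1-yl)-1,5-dimethylbicyclo[3.2.0]heptan-6-ol (C6, C7 and side-chain carbinol uncontrolled) | COc1cc(C)c2c(c1)CC[C@](C)(CC(O)C1C(O)(C#CC(C)(C)O)[C@@]3(C)CCC[C@]31C)O2 | intermediate
18 | (1S,5S)-7-{1-hydroxy-2-[(2R)-6-methoxy-2,8-dimethylchroman-2-yl]ethyl}-6-(3-hydroxy-3-methylbutyl)-1,5-dimethylbicyclo[3.2.0]heptan-6-ol (same three centres uncontrolled) | COc1cc(C)c2c(c1)CC[C@](C)(CC(O)C1C(O)(CCC(C)(C)O)[C@@]3(C)CCC[C@]31C)O2 | intermediate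
19 | 1-[(1S,5S)-6-hydroxy-6-(3-hydroxy-3-methylbutyl)-1,5-dimethylbicyclo[3.2.0]heptan-7-yl]-2-[(2R)-6-methoxy-2,8-dimethylchroman-2-yl]ethan-1-one | COc1cc(C)c2c(c1)CC[C@](C)(CC(=O)C1C(O)(CCC(C)(C)O)[C@@]3(C)CCC[C@]31C)O2 | intermediate (not isolated)
20 | 4-hydroxy-1-[(1S,2S)-2-{3-[(2R)-6-methoxy-2,8-dimethylchroman-2-yl]-2-oxopropyl}-1,2-dimethylcyclopentyl]-4-methylpentan-1-one | COc1cc(C)c2c(c1)CC[C@](C)(CC(=O)C[C@@]1(C)[C@](C(=O)CCC(C)(C)O)(C)CCC1)O2 | intermediate (not isolated)
21 | (3aS,7aS)-5-(2-hydroxy-2-methylpropyl)-6-{[(2R)-6-methoxy-2,8-dimethylchroman-2-yl]methyl}-3a,7a-dimethyl-1,2,3,3a,7,7a-hexahydro-4H-inden-4-one | COc1cc(C)c2c(c1)CC[C@](C)(CC1=C(CC(C)(C)O)C(=O)[C@@]3(C)CCC[C@@]3(C)C1)O2 | target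

**Step count.** Total: 9 steps. Longest linear sequence: 7 steps (1, 2, 3, 4, 7, 8, 9).

**Steps most likely to fail**

Step 6. The auxiliary may discriminate poorly between the two enantiomeric orientations of the symmetric alkene, and cycloaddition to a tetrasubstituted alkene may be slow enough for the unsubstituted keteniminium ion to oligomerise. The fallback sets out from 10 and rejoins the route at 13. Dichloroketene (trichloroacetyl chloride, Zn–Cu, Et2O) is added to 10 to give the racemic cis-fused dichlorocyclobutanone F1, and Zn/AcOH dechlorination gives the racemic ketone F2. Addition of lithiated (S)-N,S-dimethyl-S-phenylsulfoximine should give two diastereomeric β-hydroxysulfoximines, F3 from the (1S,5S) ketone and F4 from the (1R,5R) ketone, which are separated by chromatography. Thermolysis of F3 in refluxing toluene releases the sulfoximine and returns 13 as a single enantiomer.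

Step 9. Under base the newly formed ketone may enolise towards the chroman and expel the aryloxide (retro-oxa-Michael), which would open the chroman and erase C2 in competition with ring closure; the sequence may also stall before dehydration. The fallback sets out from 13 and 7 and rejoins at 21; it closes the same C5=C6 bond by olefination without hydroxide. The aldol of step 7 is quenched with NH4Cl to give the free β-hydroxy ketone F5, and Dess–Martin oxidation gives the 2-acylcyclobutanone F6. LiOH in THF/H2O opens the strained ring by retro-Claisen cleavage to keto acid F7, and isopropenyl acetate with catalytic TsOH gives enol lactone F8. Phosphonate F9 is made from 3 and trimethyl phosphite (Arbuzov reaction) and lithiated with n-BuLi. It opens F8 at the lactone carbonyl (phosphonate variant of the Fujimoto–Belleau reaction) to the β-ketophosphonate F10, which is formed beside the ketone enolate regiodefined at the ring CH2. After proton exchange on warming, intramolecular Horner–Wadsworth–Emmons olefination should give the isopropenyl enone F11. Mukaiyama hydration (Co(acac)2, PhSiH3, O2) of the 1,1-disubstituted alkene then gives 21.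

Step 7. The lithium aldolate may revert by retro-aldol or be deprotonated at C7 before the acetylide has added to the hindered carbonyl, so that 13 and 7 are returned or conversion is incomplete. The fallback sets out from 13 and 7 and rejoins at 17 by a stepwise, protected sequence. The aldolate is silylated in the flask with TESCl and the β-silyloxy ketone F12 is isolated, which removes the retro-aldol pathway. The less basic cerium acetylide (16 with CeCl3, THF, −78 °C) is added to give F13, and TBAF removes the silyl group to return 17.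

Further compounds
F1 | step 6 | rac-7,7-dichloro-1,5-dimethylbicyclo[3.2.0]heptan-6-one (cis-fused, one enantiomer drawn) | O=C1[C@@]2(C)CCC[C@@]2(C)C1(Cl)Cl
F2 | step 6 | rac-1,5-dimethylbicyclo[3.2.0]heptan-6-one (cis-fused, one enantiomer drawn) | O=C1[C@@]2(C)CCC[C@@]2(C)C1
F3 | step 6 | (1S,5S)-1,5-dimethyl-6-{[(S)-N-methyl-S-phenylsulfonimidoyl]methyl}bicyclo[3.2.0]heptan-6-ol | CN=[S@@](CC1(O)[C@@]2(C)CCC[C@@]2(C)C1)(=O)c1ccccc1
F4 | step 6 | (1R,5R)-1,5-dimethyl-6-{[(S)-N-methyl-S-phenylsulfonimidoyl]methyl}bicyclo[3.2.0]heptan-6-ol | CN=[S@@](CC1(O)[C@]2(C)CCC[C@]2(C)C1)(=O)c1ccccc1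
F5 | step 9 | (1S,5S)-7-{1-hydroxy-2-[(2R)-6-methoxy-2,8-dimethylchroman-2-yl]ethyl}-1,5-dimethylbicyclo[3.2.0]heptan-6-one | COc1cc(C)c2c(c1)CC[C@](C)(CC(O)C1C(=O)[C@@]3(C)CCC[C@]31C)O2
F6 | step 9 | (1S,5S)-7-{2-[(2R)-6-methoxy-2,8-dimethylchroman-2-yl]acetyl}-1,5-dimethylbicyclo[3.2.0]heptan-6-one | COc1cc(C)c2c(c1)CC[C@](C)(CC(=O)C1C(=O)[C@@]3(C)CCC[C@]31C)O2
F7 | step 9 | (1S,2S)-2-{3-[(2R)-6-methoxy-2,8-dimethylchroman-2-yl]-2-oxopropyl}-1,2-dimethylcyclopentane-1-carboxylic acid | COc1cc(C)c2c(c1)CC[C@](C)(CC(=O)C[C@@]1(C)[C@](C(=O)O)(C)CCC1)O2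
F8 | step 9 | (4aS,7aS)-3-{[(2R)-6-methoxy-2,8-dimethylchroman-2-yl]methyl}-4a,7a-dimethyl-5,6,7,7a-tetrahydrocyclopenta[c]pyran-1(4aH)-one | COc1cc(C)c2c(c1)CC[C@](C)(CC1=C[C@]3(C)CCC[C@]3(C)C(=O)O1)O2
F9 | step 9 | dimethyl (3-methylbut-3-en-1-yl)phosphonate | C=C(C)CCP(=O)(OC)OC
F10 | step 9 | dimethyl {1-[(1S,2S)-2-{3-[(2R)-6-methoxy-2,8-dimethylchroman-2-yl]-2-oxopropyl}-1,2-dimethylcyclopentyl]-4-methyl-1-oxopent-4-en-2-yl}phosphonate | COc1cc(C)c2c(c1)CC[C@](C)(CC(=O)C[C@@]1(C)[C@](C(=O)C(CC(C)=C)P(=O)(OC)OC)(C)CCC1)O2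
F11 | step 9 | (3aS,7aS)-6-{[(2R)-6-methoxy-2,8-dimethylchroman-2-yl]methyl}-3a,7a-dimethyl-5-(2-methylprop-2-en-1-yl)-1,2,3,3a,7,7a-hexahydro-4H-inden-4-one | COc1cc(C)c2c(c1)CC[C@](C)(CC1=C(CC(C)=C)C(=O)[C@@]3(C)CCC[C@@]3(C)C1)O2
F12 | step 7 | (1S,5S)-7-{2-[(2R)-6-methoxy-2,8-dimethylchroman-2-yl]-1-(triethylsilyloxy)ethyl}-1,5-dimethylbicyclo[3.2.0]heptan-6-one | COc1cc(C)c2c(c1)CC[C@](C)(CC(O[Si](CC)(CC)CC)C1C(=O)[C@@]3(C)CCC[C@]31C)O2
F13 | step 7 | (1S,5S)-6-(3-hydroxy-3-methylbut-1-yn-1-yl)-7-{2-[(2R)-6-methoxy-2,8-dimethylchroman-2-yl]-1-(triethylsilyloxy)ethyl}-1,5-dimethylbicyclo[3.2.0]heptan-6-ol | COc1cc(C)c2c(c1)CC[C@](C)(CC(O[Si](CC)(CC)CC)C1C(O)(C#CC(C)(C)O)[C@@]3(C)CCC[C@]31C)O2
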